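The depside ester is disconnected into benzyl olivetolate and the ring A acid, 2,4-dimethoxy-6-(2-oxopentyl)benzoic acid, which comes from a homophthalate through its 3-propyl enol lactone. Everything rests on building that homophthalate by C–C σ-bond insertion: in ring A the carbon bearing the depside carbonyl (C1) and the carbon bearing the CH2 of the oxopentyl chain (C6) are neighbours, with a methoxy oxygen on C2. 3,5-Dimethoxybenzyne, released by fluoride from an ortho-silylaryl triflate whose silicon sits between the triflate and a methoxy group, inserts into the CH2–C(=O) bond of dimethyl malonate, so both aryl–carbon bonds form at once in the required orientation.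

Key step: step 4

Remark: ring A is numbered as a benzoyl unit (C1 carries the depside carbonyl, C2 and C4 the methoxy groups, C6 the 2-oxopentyl chain); ring B is the olivetolic acid ring. The target has no stereocentre.
Assumption: the 2-OH of ring B, hydrogen-bonded to the neighbouring ester carbonyl, is left unprotected during the coupling, so ring B carries only a benzyl ester.

Step 1
Reactants: 1 3,5-dimethoxyphenol
Product: 2 2-bromo-3,5-dimethoxyphenol
Conditions: NBS (1.0 equiv), CH2Cl2, −78 °C to rt
Reagents that add atoms: N-bromosuccinimide, O=C1CCC(=O)N1Br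
Why: Electrophilic aromatic bromination of an activated phenol, in which hydrogen-bond-guided delivery of NBS in a non-polar solvent and the shielding of C4 by two flanking methoxy groups should direct bromine to C2 next to the hydroxyl, while one equivalent at low temperature limits twofold bromination.

Step 2
Reactants: 2 2-bromo-3,5-dimethoxyphenol
Product: 3 (2-bromo-3,5-dimethoxyphenoxy)trimethylsilane
Conditions: HMDS, THF, 70 °C; evaporate
Reagents that add atoms: hexamethyldisilazane, C[Si](C)(C)N[Si](C)(C)C
Why: O-Silylation of a phenol with hexamethyldisilazane releases only ammonia, so the moisture-sensitive aryl silyl ether should be usable after evaporation.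

Step 3
Reactants: 3 (2-bromo-3,5-dimethoxyphenoxy)trimethylsilane
Product: 6 3,5-dimethoxy-2-(trimethylsilyl)phenyl trifluoromethanesulfonate, via aryllithium 4 (not isolated), via lithium 2-silylphenoxide 5 (not isolated)
Conditions: n-BuLi, THF, −100 °C; then Tf2O, −100 to −78 °C
Reagents that add atoms: trifluoromethanesulfonic anhydride, O=S(=O)(OS(=O)(=O)C(F)(F)F)C(F)(F)F
Why: Bromine–lithium exchange gives aryllithium 4, an anionic 1,3 O-to-C silyl shift (retro-Brook rearrangement) turns it into phenoxide 5, and O-sulfonylation with triflic anhydride completes the standard sequence to an ortho-silylaryl triflate.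

Step 4
Reactants: 6 3,5-dimethoxy-2-(trimethylsilyl)phenyl trifluoromethanesulfonate; 7 dimethyl malonate
Product: 10 methyl 2,4-dimethoxy-6-(2-methoxy-2-oxoethyl)benzoate, via 3,5-dimethoxybenzyne 8 (not isolated), via potassium benzocyclobutenoxide 9 (not isolated)
Conditions: KF, 18-crown-6, THF, rt; 6 added slowly to excess 7
Reagents that add atoms: none
Why: Fluoride attacks silicon of 6 and 1,2-elimination of triflate gives aryne 8; the potassium enolate of 7 adds to the aryne carbon remote from the methoxy group, the aryl anion so formed closes onto one ester carbonyl to give benzocyclobutenoxide 9, and retro-aldol-type fragmentation of the strained ring gives the arylacetate enolate, which is protonated by fresh malonate so that the malonate enolate is regenerated. The closest known reaction type is the insertion of arynes from silylaryl triflates into the C–C σ-bond of malonates and β-keto esters (aryne acyl-alkylation). The only ring closed is the transient four-membered ring of 9 (4-exo-trig), which reopens in the same step, so no ring is added to the skeleton and no stereocentre is formed. Regioselectivity is required and is secured by the methoxy group next to the triple bond: its inductive withdrawal distorts the aryne so that the nucleophile enters at the distal carbon and the negative charge develops beside the methoxy-bearing carbon, which places the ester carbonyl next to OMe and the CH2CO2Me arm on the far side, as in ring A. Insertion should win over simple protonation of the aryl anion (α-arylation) because the carbonyl attack is intramolecular in an aprotic medium, and excess malonate should suppress a second arylation of the product.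

Step 5
Reactants: 10 methyl 2,4-dimethoxy-6-(2-methoxy-2-oxoethyl)benzoate
Product: 11 2-(carboxymethyl)-4,6-dimethoxybenzoic acid
Conditions: KOH, EtOH/H2O, reflux; then aq. HCl, 0 °C
Reagents that add atoms: potassium hydroxide, [K+].[OH-]
Why: Saponification (acyl-oxygen ester hydrolysis) should cleave the unhindered arylacetate quickly and the di-ortho-substituted benzoate on prolonged reflux, and acidification should give the homophthalic acid.

Step 6
Reactants: 11 2-(carboxymethyl)-4,6-dimethoxybenzoic acid; 12 butyryl chloride
Product: 16 6,8-dimethoxy-3-propyl-1H-isochromen-1-one, via homophthalic anhydride 13 (not isolated), via 4-butanoyl anhydride 14 (not isolated), via isocoumarin-4-carboxylic acid 15 (not isolated)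
Conditions: excess 12, neat, reflux (bath 200 °C), 4 h
Reagents that add atoms: none
Why: Thermal condensation of a homophthalic acid with an acyl chloride, the standard entry to 3-alkylisocoumarins, should proceed by dehydration to anhydride 13, C-acylation at the doubly activated C4 to 14, acyl transfer from the aryl carbonyl to the enol oxygen to give 15, and thermal decarboxylation.

Step 7
Reactants: 16 6,8-dimethoxy-3-propyl-1H-isochromen-1-one
Product: 17 2,4-dimethoxy-6-(2-oxopentyl)benzoic acid
Conditions: KOH (5% aq.), EtOH, reflux; then cold dil. HCl to pH 3, extract at once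
Reagents that add atoms: potassium hydroxide, [K+].[OH-]
Why: Alkaline hydrolysis of the enol lactone opens the ring at the lactone carbonyl and the released enolate tautomerises to the ketone, while cold, mild acidification should avoid re-closure.

Step 8
Reactants: 18 olivetolic acid
Product: 19 benzyl 2,4-dihydroxy-6-pentylbenzoate
Conditions: BnBr, KHCO3, DMF, rt
Reagents that add atoms: benzyl bromide, BrCc1ccccc1
Why: Carboxylate O-alkylation (SN2) under hydrogen carbonate buffering, where only the carboxylic acid is deprotonated so both phenols stay free, and room temperature should avoid decarboxylation of the resorcylic acid.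

Step 9
Reactants: 17 2,4-dimethoxy-6-(2-oxopentyl)benzoic acid; 19 benzyl 2,4-dihydroxy-6-pentylbenzoate
Product: 20 benzyl 4-{[2,4-dimethoxy-6-(2-oxopentyl)benzoyl]oxy}-2-hydroxy-6-pentylbenzoate
Conditions: DCC, DMAP (cat.), CH2Cl2, 0 °C to rt; DCC added last
Reagents that add atoms: none
Why: Steglich esterification should acylate only the more acidic, unhindered 4-OH because the 2-OH is tied in a hydrogen bond to the flanking ester carbonyl, and the cold, near-neutral carbodiimide conditions are chosen to limit enol-lactonisation of the activated keto acid back to 16, which could be recycled through step 7.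

Step 10
Reactants: 20 benzyl 4-{[2,4-dimethoxy-6-(2-oxopentyl)benzoyl]oxy}-2-hydroxy-6-pentylbenzoate
Product: 21 4-{[2,4-dimethoxy-6-(2-oxopentyl)benzoyl]oxy}-2-hydroxy-6-pentylbenzoic acid
Conditions: H2 (1 atm), Pd/C, EtOAc, rt
Reagents that add atoms: none
Why: Catalytic hydrogenolysis of the benzyl ester under neutral conditions should leave the aryl ester, the dialkyl ketone and the aryl methyl ethers untouched and exposes the depside to neither acid nor base.

Compound list
1 | 3,5-dimethoxyphenol | COc1cc(O)cc(OC)c1 | starting material
2 | 2-bromo-3,5-dimethoxyphenol | COc1cc(O)c(Br)c(OC)c1 | intermediate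
3 | (2-bromo-3,5-dimethoxyphenoxy)trimethylsilane | COc1cc(O[Si](C)(C)C)c(Br)c(OC)c1 | intermediate
4 | [2,4-dimethoxy-6-(trimethylsilyloxy)phenyl]lithium | [Li]c1c(OC)cc(OC)cc1O[Si](C)(C)C | intermediate
5 | lithium 3,5-dimethoxy-2-(trimethylsilyl)phenolate | [Li+].[O-]c1cc(OC)cc(OC)c1[Si](C)(C)C | intermediate
6 | 3,5-dimethoxy-2-(trimethylsilyl)phenyl trifluoromethanesulfonate | COc1cc(OC)c([Si](C)(C)C)c(OS(=O)(=O)C(F)(F)F)c1 | intermediate
7 | dimethyl malonate | COC(=O)CC(=O)OC | starting material
8 | 3,5-dimethoxybenzyne (1,2-didehydro-3,5-dimethoxybenzene) | COC1=CC(OC)=CC#C1 | intermediate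
9 | potassium 3,5,7-trimethoxy-8-(methoxycarbonyl)bicyclo[4.2.0]octa-1,3,5-trien-7-olate | COC(=O)C1c2cc(OC)cc(OC)c2C1([O-])OC.[K+] | intermediate
10 | methyl 2,4-dimethoxy-6-(2-methoxy-2-oxoethyl)benzoate | COC(=O)Cc1cc(OC)cc(OC)c1C(=O)OC | intermediate
11 | 2-(carboxymethyl)-4,6-dimethoxybenzoic acid | OC(=O)Cc1cc(OC)cc(OC)c1C(=O)O | intermediate
12 | butyryl chloride | CCCC(=O)Cl | starting material
13 | 6,8-dimethoxyisochromane-1,3-dione | COc1cc(OC)c2C(=O)OC(=O)Cc2c1 | intermediate
14 | 4-butanoyl-6,8-dimethoxyisochromane-1,3-dione | CCCC(=O)C1C(=O)OC(=O)c2c(OC)cc(OC)cc21 | intermediate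
15 | 6,8-dimethoxy-1-oxo-3-propyl-1H-isochromene-4-carboxylic acid | CCCC1=C(C(=O)O)c2cc(OC)cc(OC)c2C(=O)O1 | intermediate
16 | 6,8-dimethoxy-3-propyl-1H-isochromen-1-one | CCCC1=Cc2cc(OC)cc(OC)c2C(=O)O1 | intermediate
17 | 2,4-dimethoxy-6-(2-oxopentyl)benzoic acid | CCCC(=O)Cc1cc(OC)cc(OC)c1C(=O)O | intermediate
18 | olivetolic acid (2,4-dihydroxy-6-pentylbenzoic acid) | CCCCCc1cc(O)cc(O)c1C(=O)O | starting material
19 | benzyl 2,4-dihydroxy-6-pentylbenzoate | CCCCCc1cc(O)cc(O)c1C(=O)OCc1ccccc1 | intermediate
20 | benzyl 4-{[2,4-dimethoxy-6-(2-oxopentyl)benzoyl]oxy}-2-hydroxy-6-pentylbenzoate | CCCCCc1cc(OC(=O)c2c(CC(=O)CCC)cc(OC)cc2OC)cc(O)c1C(=O)OCc1ccccc1 | intermediate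
21 | 4-{[2,4-dimethoxy-6-(2-oxopentyl)benzoyl]oxy}-2-hydroxy-6-pentylbenzoic acid | CCCCCc1cc(OC(=O)c2c(CC(=O)CCC)cc(OC)cc2OC)cc(O)c1C(=O)O | target

Total step count: 10.
Longest linear sequence: 9 steps (steps 1 to 7, 9 and 10); step 8 is a one-step side branch.

Steps most likely to fail

Step 4. The aryl anion may be protonated before it closes onto the ester (plain α-arylation of the malonate), the product enolate may capture a second aryne, or the nucleophile may enter at the aryne carbon next to the methoxy group. The fallback replaces the aryne by a copper-mediated arylation of the malonate anion with an ortho-bromobenzoate (Hurtley reaction). It sets out from dimethyl malonate 7, which is deprotonated with NaH and coupled (CuBr cat., excess 7, 70 °C) with purchased 2-bromo-4,6-dimethoxybenzoic acid F1 to give 2-(1,3-dimethoxy-1,3-dioxopropan-2-yl)-4,6-dimethoxybenzoic acid F2. Hydrolysis with aqueous NaOH at reflux, then acidification with gentle warming to decarboxylate the arylmalonic acid, should give diacid 11, where the route is rejoined before step 6.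

Step 9. The activated carboxyl group may be captured intramolecularly by the enol of the side-chain ketone faster than by the phenol, which returns the enol lactone; acylation at the chelated 2-OH is a lesser concern. The fallback masks the ketone before any carboxyl activation. It sets out from keto acid 17, whose carboxylate is alkylated (BnBr, KHCO3, DMF) to benzyl 2,4-dimethoxy-6-(2-oxopentyl)benzoate F3. Ketalisation with 1,2-bis(trimethylsilyloxy)ethane and catalytic Me3SiOTf in CH2Cl2 at −78 °C should give benzyl 2,4-dimethoxy-6-[(2-propyl-1,3-dioxolan-2-yl)methyl]benzoate F4. Hydrogenolysis (H2, Pd/C) frees 2,4-dimethoxy-6-[(2-propyl-1,3-dioxolan-2-yl)methyl]benzoic acid F5, and Steglich coupling with 19 (DCC, DMAP) should give benzyl 4-({2,4-dimethoxy-6-[(2-propyl-1,3-dioxolan-2-yl)methyl]benzoyl}oxy)-2-hydroxy-6-pentylbenzoate F6. Mild deketalisation (pyridinium p-toluenesulfonate, wet acetone) returns to 20, before step 10.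

Step 1. Bromination may occur para to the hydroxyl (at C4) or twice. The fallback installs silicon by carbamate-directed ortho-metalation in place of halogenation. It sets out from phenol 1, which is carbamoylated with isopropyl isocyanate (Et3N cat., CH2Cl2) to 3,5-dimethoxyphenyl N-isopropylcarbamate F7. In-situ N-silylation (t-BuMe2SiOTf, TMEDA), lithiation between the carbamate and the methoxy group (n-BuLi, −78 °C), quench with Me3SiCl and aqueous NaHSO4 work-up should give 3,5-dimethoxy-2-(trimethylsilyl)phenyl N-isopropylcarbamate F8. Carbamate cleavage (DBU, Et2NH, MeCN, 40 °C) liberates 3,5-dimethoxy-2-(trimethylsilyl)phenol F9, which is triflated in the same flask with PhNTf2 to give 6, where the route is rejoined before step 4.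

Further compounds
F1 | step 4 | 2-bromo-4,6-dimethoxybenzoic acid | COc1cc(Br)c(C(=O)O)c(OC)c1
F2 | step 4 | 2-(1,3-dimethoxy-1,3-dioxopropan-2-yl)-4,6-dimethoxybenzoic acid | COC(=O)C(C(=O)OC)c1cc(OC)cc(OC)c1C(=O)O
F3 | step 9 | benzyl 2,4-dimethoxy-6-(2-oxopentyl)benzoate | CCCC(=O)Cc1cc(OC)cc(OC)c1C(=O)OCc1ccccc1
F4 | step 9 | benzyl 2,4-dimethoxy-6-[(2-propyl-1,3-dioxolan-2-yl)methyl]benzoate | CCCC1(Cc2cc(OC)cc(OC)c2C(=O)OCc2ccccc2)OCCO1
F5 | step 9 | 2,4-dimethoxy-6-[(2-propyl-1,3-dioxolan-2-yl)methyl]benzoic acid | CCCC1(Cc2cc(OC)cc(OC)c2C(=O)O)OCCO1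
F6 | step 9 | benzyl 4-({2,4-dimethoxy-6-[(2-propyl-1,3-dioxolan-2-yl)methyl]benzoyl}oxy)-2-hydroxy-6-pentylbenzoate | CCCCCc1cc(OC(=O)c2c(CC3(CCC)OCCO3)cc(OC)cc2OC)cc(O)c1C(=O)OCc1ccccc1
F7 | step 1 | 3,5-dimethoxyphenyl N-isopropylcarbamate | COc1cc(OC)cc(OC(=O)NC(C)C)c1
F8 | step 1 | 3,5-dimethoxy-2-(trimethylsilyl)phenyl N-isopropylcarbamate | COc1cc(OC)c([Si](C)(C)C)c(OC(=O)NC(C)C)c1
F9 | step 1 | 3,5-dimethoxy-2-(trimethylsilyl)phenol | COc1cc(O)c([Si](C)(C)C)c(OC)c1
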